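The numbers in the tables are simulated for substances that don't exist.

You put 3 questions to this flask, and a quick number needs something frozen first.

the same everywhere: substrate 0.010 M; reagent 1.05 equiv
- north-west: capture agent 5 mM; run made earlier
- south-west: capture agent 20 mM; run made earlier
- flask: capture agent 10.0 mM; time 1.0 h

| run | time / min | bis adduct / % |
|---|---|---|
| north-west | 3.00 | 4.1 |
| north-west | 6.00 | 7.8 |
| north-west | 10.0 | 9.7 |
| north-west | 15.0 | 10.4 |
| north-west | 25.0 | 9.4 |
| north-west | 40.0 | 7.5 |
| north-west | 80.0 | 5.8 |
| south-west | 3.00 | 4.5 |
| south-west | 6.00 | 6.3 |
| south-west | 10.0 | 7.5 |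
| south-west | 15.0 | 8.5 |
| south-west | 25.0 | 7.3 |
| south-west | 40.0 | 5.7 |
| south-west | 80.0 | 4.8 |

(readings scatter by 0.5 percentage points)

- time, not beyond 1.0 h, at which the flask holds most bis adduct
- the amount of bis adduct, in percent of the substrate charged, at that time
- the first time at which bis adduct reaches 4.6%, in the same percent

- steps under discussion: single product + capture agent -> trapped intermediate; bis adduct <-> isomer of the product; substrate + reagent -> single product; reagent + single product -> bis adduct

Take the steps under discussion. Substrate and reagent give single product, and reagent and single product give bis adduct, while capture and isomerisation touch neither substrate nor reagent. So each step leaves c(reagent) − c(substrate) + c(bis adduct) + c(isomer of the product) unchanged. At 1.05 equiv this sum is 5.00% of the substrate charged, and I call it the surplus.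

Your flask lies one doubling of capture agent from each run. The runs' highest readings, 10.4% and 8.5%, both stand at 15.0 min, so I commit to their geometric mean, 9.40%, near that time. At 3.00 min both runs read just under 4.6%, so I expect that level a little later. That height exceeds the surplus, so at the peak I expect c(substrate) at least 4.4 percentage points above c(reagent): despite its excess charge, reagent is the limiting reagent.

Your hunch, the forecast, gives 9.6% at 0.25 h, a little above my height, and 4.6% at 0.057 h, from a “saturating dependence on capture agent”.

The flask gives 9.21% at 0.229 h, and 4.6% at 0.0532 h.

    single product + capture agent → trapped intermediate (k = 0.0936 M⁻¹ s⁻¹)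
    bis adduct ⇌ isomer of the product (K = 2.13, k = 5.68 × 10⁻⁴ s⁻¹)
    substrate + reagent → single product (k = 0.807 M⁻¹ s⁻¹)
    reagent + single product → bis adduct (k = 0.127 M⁻¹ s⁻¹)

After 1.00 h this flask holds 0.29% of its reagent charge, with substrate 9.67%, bis adduct 5.40% and isomer of the product 8.97%, and the surplus adds up to 5.00%. Now charge 1.80 equiv of reagent, all else held, and the surplus becomes 80.0%. After 1.00 h that neighbour flask has substrate 0% and reagent 17% of its own charge, which is 30.2% of the substrate charged. Beside that reagent, the neighbour flask holds 49.9% of the surplus, as bis adduct 19.7% and isomer of the product 30.2%.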